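The oxolane (O1, C2 bearing the phenolic arene, C3, C4, C5 bearing the trimethoxyphenyl group) is cut at O1–C5 and C2–C3 into an aryl aldehyde (O1, C2) and a donor–acceptor cyclopropane (C3–C4–C5). A Lewis-acid (3+2) cycloaddition expands the three-membered carbocycle to the five-membered ether in one operation, exploiting benzylic C5 as donor carbon and C3 as malonate carbon. The precursor is a trans-2-aryl-3-(benzyloxymethyl)cyclopropane-1,1-diester made by organocatalytic cyclopropanation. Its C4 stereocentre is the only one that has to persist, since C3, C2 and C5 are afterwards relayed from it to the all-trans array by equilibration.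

Key step: step 4

Remark: the oxolane numbering of the target is used throughout (C2 carries the 4-hydroxy-3,5-dimethoxyphenyl group, C5 the 3,4,5-trimethoxyphenyl group). Compounds 1, 2 and 6 and both enantiomers of the diphenylprolinol silyl ether catalyst are assumed to be purchasable.

Step 1
Reactants: 1 (E)-3-(3,4,5-trimethoxyphenyl)prop-2-enal; 2 dimethyl 2-bromomalonate
Product: 3 dimethyl (2S,3R)-2-formyl-3-(3,4,5-trimethoxyphenyl)cyclopropane-1,1-dicarboxylate
Conditions: (R)-2-[diphenyl(trimethylsilyloxy)methyl]pyrrolidine (20 mol %), 2,6-lutidine (1.1 equiv), CH2Cl2, 0 °C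
Reagents that add atoms: none
Why: In this organocatalytic Michael-initiated ring closure, the iminium ion of 1 should take up the bromomalonate at the β-carbon on the face away from the diphenyl(silyloxy)methyl group and the enamine then closes by 3-exo-tet alkylation, setting the aryl-bearing carbon (R) under catalyst control and the formyl-bearing carbon (S, trans to aryl) under substrate control.

Step 2
Reactants: 3 dimethyl (2S,3R)-2-formyl-3-(3,4,5-trimethoxyphenyl)cyclopropane-1,1-dicarboxylate
Product: 4 dimethyl (2S,3R)-2-(hydroxymethyl)-3-(3,4,5-trimethoxyphenyl)cyclopropane-1,1-dicarboxylate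
Conditions: NaBH4, MeOH–CH2Cl2, −40 °C; AcOH quench; used crude
Reagents that add atoms: none
Why: Chemoselective borohydride reduction of the aldehyde beside the methyl esters should give the primary alcohol with both stereocentres untouched, the low temperature and acidic quench holding back lactonisation onto the cis ester.

Step 3
Reactants: 4 dimethyl (2S,3R)-2-(hydroxymethyl)-3-(3,4,5-trimethoxyphenyl)cyclopropane-1,1-dicarboxylate
Product: 5 dimethyl (2S,3R)-2-[(benzyloxy)methyl]-3-(3,4,5-trimethoxyphenyl)cyclopropane-1,1-dicarboxylate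
Conditions: BnOC(=NH)CCl3 (1.5 equiv), TfOH (5 mol %), CH2Cl2–cyclohexane, 0 °C
Reagents that add atoms: benzyl 2,2,2-trichloroacetimidate, N=C(OCc1ccccc1)C(Cl)(Cl)Cl
Why: Acid-catalysed O-benzylation with a trichloroacetimidate should install the ether without generating the alkoxide that would lactonise onto the cis ester, and it creates no stereocentre.

Step 4
Reactants: 5 dimethyl (2S,3R)-2-[(benzyloxy)methyl]-3-(3,4,5-trimethoxyphenyl)cyclopropane-1,1-dicarboxylate; 6 4-(benzyloxy)-3,5-dimethoxybenzaldehyde
Product: 7 dimethyl (2S,4S,5S)-2-[4-(benzyloxy)-3,5-dimethoxyphenyl]-4-[(benzyloxy)methyl]-5-(3,4,5-trimethoxyphenyl)oxolane-3,3-dicarboxylate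
Conditions: AlCl3 (20 mol %), 6 (2.5 equiv), CH2Cl2, 23 °C
Reagents that add atoms: none
Why: AlCl3 chelates the geminal diester of 5 and polarises the bond between the malonate carbon and the benzylic donor carbon, so that the carbonyl oxygen of 6 attacks the donor carbon in an SN2-like manner and the resulting malonate enolate/oxocarbenium ion pair then forms the C2–C3 bond in an aldol-type step. The closest known reaction type is the Lewis-acid-catalysed (3+2) cycloaddition of donor–acceptor cyclopropanes with aldehydes, here a two-atom ring expansion of the cyclopropane to the oxolane. The one ring that forms closes in a 5-(enolexo)-endo-trig mode (enolate carbon onto the oxocarbenium carbon) through an envelope transition state. C5 is set by stereospecific inversion at the cyclopropane donor carbon, which places its aryl group cis to the retained benzyloxymethyl group at C4, and C2 is set by the envelope that holds both aryl groups pseudo-equatorial (2,5-cis). The step needs cleavage of the malonate–C(aryl) bond and not the malonate–C(CH2OBn) bond, which the cation-stabilising trimethoxyphenyl donor secures, and tolerance of the benzyl ethers, which the catalytic Lewis-acid loading at ambient temperature should secure. Since C2, C3 and C5 are equilibrated later, only the C4 configuration has to survive this step.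

Step 5
Reactants: 7 dimethyl (2S,4S,5S)-2-[4-(benzyloxy)-3,5-dimethoxyphenyl]-4-[(benzyloxy)methyl]-5-(3,4,5-trimethoxyphenyl)oxolane-3,3-dicarboxylate
Product: 9 methyl (2R,3R,4S,5S)-2-[4-(benzyloxy)-3,5-dimethoxyphenyl]-4-[(benzyloxy)methyl]-5-(3,4,5-trimethoxyphenyl)oxolane-3-carboxylate, via C3-epimeric methyl ester 8 (not isolated)
Conditions: LiCl, H2O, DMSO, 150 °C; then NaOMe (0.2 equiv), MeOH, 23 °C
Reagents that add atoms: none
Why: Krapcho demethoxycarbonylation (chloride attack on a methyl ester, loss of CO2, protonation of the ester enolate) removes one ester, and methoxide equilibration by enolisation should converge the C3 epimers on the ester trans to both the C2 aryl and the C4 benzyloxymethyl group (3R), reversible retro-oxa-Michael opening only reinforcing the trans C2/C3 arrangement.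

Step 6
Reactants: 9 methyl (2R,3R,4S,5S)-2-[4-(benzyloxy)-3,5-dimethoxyphenyl]-4-[(benzyloxy)methyl]-5-(3,4,5-trimethoxyphenyl)oxolane-3-carboxylate
Product: 10 methyl (2R,3R,4S,5R)-2-[4-(benzyloxy)-3,5-dimethoxyphenyl]-4-[(benzyloxy)methyl]-5-(3,4,5-trimethoxyphenyl)oxolane-3-carboxylate
Conditions: BF3·OEt2 (0.5 equiv), CH2Cl2, −20 to 0 °C
Reagents that add atoms: none
Why: This is the Lewis-acid epimerisation known for 2,5-diaryloxolane lignans (reversible heterolysis of the benzylic C5–O1 bond to a trialkoxybenzyl cation and re-closure by the pendant oxygen), and it should invert C5 under thermodynamic control to relieve the cis C4/C5 interaction, with C3 and C4 as fixed anchors, giving the all-trans ester.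

Step 7
Reactants: 10 methyl (2R,3R,4S,5R)-2-[4-(benzyloxy)-3,5-dimethoxyphenyl]-4-[(benzyloxy)methyl]-5-(3,4,5-trimethoxyphenyl)oxolane-3-carboxylate
Product: 11 {(2R,3S,4S,5R)-2-[4-(benzyloxy)-3,5-dimethoxyphenyl]-4-[(benzyloxy)methyl]-5-(3,4,5-trimethoxyphenyl)oxolan-3-yl}methanol
Conditions: LiAlH4, THF, 0 °C
Reagents that add atoms: none
Why: Hydride reduction of the methyl ester to the primary alcohol should leave the ethers and all four stereocentres untouched and removes the last epimerisable position.

Step 8
Reactants: 11 {(2R,3S,4S,5R)-2-[4-(benzyloxy)-3,5-dimethoxyphenyl]-4-[(benzyloxy)methyl]-5-(3,4,5-trimethoxyphenyl)oxolan-3-yl}methanol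
Product: 12 4-[(2R,3S,4S,5R)-3,4-bis(hydroxymethyl)-5-(3,4,5-trimethoxyphenyl)oxolan-2-yl]-2,6-dimethoxyphenol (CID56680032)
Conditions: H2 (1 atm), 10% Pd/C, EtOAc–MeOH, 23 °C
Reagents that add atoms: none
Why: Palladium-catalysed hydrogenolysis should cleave the aryl benzyl ether and the alkyl benzyl ether under neutral conditions in which the much slower-reacting ring C–O bonds and the stereocentres remain intact.

Compound list
1 | (E)-3-(3,4,5-trimethoxyphenyl)prop-2-enal | COc1cc(/C=C/C=O)cc(OC)c1OC | starting material
2 | dimethyl 2-bromomalonate | COC(=O)C(Br)C(=O)OC | starting material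
3 | dimethyl (2S,3R)-2-formyl-3-(3,4,5-trimethoxyphenyl)cyclopropane-1,1-dicarboxylate | COc1cc([C@H]2[C@H](C=O)C2(C(=O)OC)C(=O)OC)cc(OC)c1OC | intermediate
4 | dimethyl (2S,3R)-2-(hydroxymethyl)-3-(3,4,5-trimethoxyphenyl)cyclopropane-1,1-dicarboxylate | COc1cc([C@H]2[C@H](CO)C2(C(=O)OC)C(=O)OC)cc(OC)c1OC | intermediate
5 | dimethyl (2S,3R)-2-[(benzyloxy)methyl]-3-(3,4,5-trimethoxyphenyl)cyclopropane-1,1-dicarboxylate | COc1cc([C@H]2[C@H](COCc3ccccc3)C2(C(=O)OC)C(=O)OC)cc(OC)c1OC | intermediate
6 | 4-(benzyloxy)-3,5-dimethoxybenzaldehyde | COc1cc(C=O)cc(OC)c1OCc1ccccc1 | starting material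
7 | dimethyl (2S,4S,5S)-2-[4-(benzyloxy)-3,5-dimethoxyphenyl]-4-[(benzyloxy)methyl]-5-(3,4,5-trimethoxyphenyl)oxolane-3,3-dicarboxylate (C2 aryl, C4 CH2OBn and C5 aryl all cis) | COc1cc([C@@H]2O[C@H](c3cc(OC)c(OC)c(OC)c3)[C@H](COCc3ccccc3)C2(C(=O)OC)C(=O)OC)cc(OC)c1OCc1ccccc1 | intermediate
8 | methyl (2R,3S,4S,5S)-2-[4-(benzyloxy)-3,5-dimethoxyphenyl]-4-[(benzyloxy)methyl]-5-(3,4,5-trimethoxyphenyl)oxolane-3-carboxylate (all-cis, C3 epimer of 9) | COc1cc([C@@H]2O[C@H](c3cc(OC)c(OC)c(OC)c3)[C@H](COCc3ccccc3)[C@@H]2C(=O)OC)cc(OC)c1OCc1ccccc1 | intermediate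
9 | methyl (2R,3R,4S,5S)-2-[4-(benzyloxy)-3,5-dimethoxyphenyl]-4-[(benzyloxy)methyl]-5-(3,4,5-trimethoxyphenyl)oxolane-3-carboxylate | COc1cc([C@@H]2O[C@H](c3cc(OC)c(OC)c(OC)c3)[C@H](COCc3ccccc3)[C@H]2C(=O)OC)cc(OC)c1OCc1ccccc1 | intermediate
10 | methyl (2R,3R,4S,5R)-2-[4-(benzyloxy)-3,5-dimethoxyphenyl]-4-[(benzyloxy)methyl]-5-(3,4,5-trimethoxyphenyl)oxolane-3-carboxylate (all-trans) | COc1cc([C@@H]2O[C@@H](c3cc(OC)c(OC)c(OC)c3)[C@H](COCc3ccccc3)[C@H]2C(=O)OC)cc(OC)c1OCc1ccccc1 | intermediate
11 | {(2R,3S,4S,5R)-2-[4-(benzyloxy)-3,5-dimethoxyphenyl]-4-[(benzyloxy)methyl]-5-(3,4,5-trimethoxyphenyl)oxolan-3-yl}methanol | COc1cc([C@@H]2O[C@@H](c3cc(OC)c(OC)c(OC)c3)[C@H](COCc3ccccc3)[C@H]2CO)cc(OC)c1OCc1ccccc1 | intermediate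
12 | 4-[(2R,3S,4S,5R)-3,4-bis(hydroxymethyl)-5-(3,4,5-trimethoxyphenyl)oxolan-2-yl]-2,6-dimethoxyphenol | COc1cc([C@@H]2O[C@@H](c3cc(OC)c(OC)c(OC)c3)[C@H](CO)[C@H]2CO)cc(OC)c1O | target

Total step count: 8. Longest linear sequence: 8 steps (1 to 12). The cycloaddition (step 4) is buffered by the later equilibrations and is judged less likely to fail than the three steps below.

Step 6 (most at risk). The ring-opened benzylic cation may be captured irreversibly instead of re-closing, either by the electron-rich arene at C2 (intramolecular Friedel–Crafts alkylation to an aryltetralin) or by the ester carbonyl oxygen. The fallback sets out from 9 and comes back at 10 and replaces the ionic equilibration by a radical one. It is a thiol-catalysed radical-chain epimerisation (polarity-reversal catalysis), in which a thiyl radical abstracts and returns the benzylic α-oxy hydrogen atoms at C2 and C5, for example with tri-tert-butoxysilanethiol (10 mol %) and a radical initiator in benzene at 60–80 °C. This should equilibrate the two benzylic centres to the all-trans isomer without any cation, the C3 and C4 hydrogens being polarity-mismatched or unactivated. It makes no new compound.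

Step 3. The hydroxymethyl group may lactonise onto the cis ester, or the triflic acid may open the activated cyclopropane, before benzyl transfer is complete. The fallback sets out from 4 and comes back at 5 and builds the ether by reductive etherification instead of alkylation. Neutral silylation with N,O-bis(trimethylsilyl)acetamide in CH2Cl2 would give dimethyl (2S,3R)-2-{[(trimethylsilyl)oxy]methyl}-3-(3,4,5-trimethoxyphenyl)cyclopropane-1,1-dicarboxylate F1. Treatment of F1 with benzaldehyde and triethylsilane under catalytic TMSOTf at −78 °C should then give 5, the oxocarbenium ion sitting on the benzaldehyde carbon and not next to the cyclopropane.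

Step 5. At 150 °C the β-alkoxy ester enolate may open the ring by elimination or retro-aldol cleavage without re-closing, or the dealkylation may stall on the hindered diester. The fallback sets out from 7 and comes back at 9 and removes the ester group by hydrolysis and thermal decarboxylation instead of nucleophilic dealkylation. Mono-saponification (KOH, 1 equiv, MeOH–H2O, 23 °C) would give the malonic half-acid (2S,4S,5S)-2-[4-(benzyloxy)-3,5-dimethoxyphenyl]-4-[(benzyloxy)methyl]-3-(methoxycarbonyl)-5-(3,4,5-trimethoxyphenyl)oxolane-3-carboxylic acid F2 (either C3 epimer). F2 should lose CO2 in toluene at 110 °C to give the mixture of 8 and 9, which the methoxide equilibration of step 5 converges on 9.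

Further compounds
F0 | step 6 | none | none
F1 | step 3 | dimethyl (2S,3R)-2-{[(trimethylsilyl)oxy]methyl}-3-(3,4,5-trimethoxyphenyl)cyclopropane-1,1-dicarboxylate | COc1cc([C@H]2[C@H](CO[Si](C)(C)C)C2(C(=O)OC)C(=O)OC)cc(OC)c1OC
F2 | step 5 | (2S,4S,5S)-2-[4-(benzyloxy)-3,5-dimethoxyphenyl]-4-[(benzyloxy)methyl]-3-(methoxycarbonyl)-5-(3,4,5-trimethoxyphenyl)oxolane-3-carboxylic acid (C3 not assigned) | COc1cc([C@@H]2O[C@H](c3cc(OC)c(OC)c(OC)c3)[C@H](COCc3ccccc3)C2(C(=O)O)C(=O)OC)cc(OC)c1OCc1ccccc1
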